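**Retrosynthetic overview**
- The target is reached by hydrogenolysis of its 5,7-di-O-benzyl ether; ring C of that flavone is opened at O1–C2 (oxidative cyclisation) to a 2'-hydroxychalcone.
- The chalcone comes from a Claisen–Schmidt condensation of bought 2'-hydroxy-4',6'-bis(benzyloxy)acetophenone (ring A) with 3-acetoxy-2,4,5-trimethoxybenzaldehyde (ring B).
- The ring B aldehyde comes from Rieche formylation of 2,3,6-trimethoxyphenyl acetate, made from 1,2,4-trimethoxybenzene by lithiation between the two flanking OMe groups, borylation, oxidation and acetylation.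
- Rings A and B are bought as benzenes; ring C (the pyranone) is the only ring formed, in step 5.

Assumption: the target has no stereocentre (it is achiral), so no stereocontrol is needed, and 2'-hydroxy-4',6'-bis(benzyloxy)acetophenone is taken as a catalogue compound.

**Step 1**
Reactants: 1 1,2,4-trimethoxybenzene
Product: 4 2,3,6-trimethoxyphenol, via (2,3,6-trimethoxyphenyl)lithium 2 (not isolated), via dimethyl (2,3,6-trimethoxyphenyl)boronate 3 (not isolated)
Conditions: n-BuLi, THF, 0 °C to rt; B(OMe)3, −78 °C to rt; AcOH, 30% H2O2, 0 °C to rt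
Reagents that add atoms: hydrogen peroxide (OO); n-butyllithium ([Li]CCCC) and trimethyl borate (COB(OC)OC) put atoms only into intermediates 2 and 3
Why: Directed ortho-metalation removes the C3–H flanked by two methoxy groups, and borylation followed by peroxide oxidation (1,2-aryl shift from boron to oxygen) places OH on that carbon; no stereocentre is formed.

**Step 2**
Reactants: 4 2,3,6-trimethoxyphenol
Product: 5 2,3,6-trimethoxyphenyl acetate
Conditions: Ac2O, pyridine, rt
Reagents that add atoms: acetic anhydride (CC(=O)OC(C)=O)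
Why: Simple O-acylation of the phenol, which turns the strongest donor on the ring into a weak one so that the methoxy groups control the next substitution.

**Step 3**
Reactants: 5 2,3,6-trimethoxyphenyl acetate
Product: 7 3-acetoxy-2,4,5-trimethoxybenzaldehyde, via 3-[chloro(methoxy)methyl]-2,5,6-trimethoxyphenyl acetate 6 (not isolated)
Conditions: Cl2CHOMe, TiCl4, CH2Cl2, −10 to 0 °C; ice-cold dilute HCl work-up
Reagents that add atoms: dichloromethyl methyl ether (COC(Cl)Cl); water (O)
Why: Rieche formylation (Friedel–Crafts type) enters the free position that is ortho to one OMe and para to another (meta to OAc) in preference to the position para to the weakly donating OAc, and the α-chloro ether hydrolyses to the aldehyde on work-up.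

**Step 4**
Reactants: 7 3-acetoxy-2,4,5-trimethoxybenzaldehyde; 8 2'-hydroxy-4',6'-bis(benzyloxy)acetophenone
Product: 11 (E)-1-[2,4-bis(benzyloxy)-6-hydroxyphenyl]-3-(3-hydroxy-2,4,5-trimethoxyphenyl)prop-2-en-1-one, via 3-hydroxy-2,4,5-trimethoxybenzaldehyde 9 (not isolated), via racemic aldol adduct 10 (not isolated)
Conditions: KOH (50% aq, excess), EtOH, rt, 48 h; then 1 M HCl to pH 3
Reagents that add atoms: none
Why: Claisen–Schmidt condensation: KOH first saponifies the aryl acetate, the enolate of 8 adds to the non-enolisable aldehyde, and E1cB loss of water gives the conjugated enone with the thermodynamically favoured E geometry.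

**Step 5**
Reactants: 11 (E)-2'-hydroxychalcone from step 4
Product: 12 5,7-bis(benzyloxy)-2-(3-hydroxy-2,4,5-trimethoxyphenyl)-4H-chromen-4-one
Conditions: I2 (10 mol%), DMSO, 130 °C, 2 h; aq Na2S2O3 work-up
Reagents that add atoms: none
Why: Iodine-catalysed oxidative cyclisation of a 2'-hydroxychalcone closes ring C by attack of the phenol oxygen on the enone β-carbon with net loss of two hydrogens, DMSO being the terminal oxidant; benzyl and methyl ethers are inert.

**Step 6**
Reactants: 12 5,7-bis(benzyloxy)-2-(3-hydroxy-2,4,5-trimethoxyphenyl)-4H-chromen-4-one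
Product: 13 5,7,3'-trihydroxy-2',4',5'-trimethoxyflavone (target)
Conditions: H2 (1 atm), 10% Pd/C, THF–MeOH 1:1, rt
Reagents that add atoms: none
Why: Catalytic hydrogenolysis cleaves both benzyl aryl ethers, while the C2=C3 bond of the γ-pyrone (a vinylogous ester) and the methyl ethers are untouched at 1 atm and room temperature.

**Compound list**
1 | 1,2,4-trimethoxybenzene | COc1ccc(OC)c(OC)c1 | starting material
2 | (2,3,6-trimethoxyphenyl)lithium | COc1ccc(OC)c([Li])c1OC | intermediate
3 | dimethyl (2,3,6-trimethoxyphenyl)boronate | COc1ccc(OC)c(B(OC)OC)c1OC | intermediate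
4 | 2,3,6-trimethoxyphenol | COc1ccc(OC)c(O)c1OC | intermediate
5 | 2,3,6-trimethoxyphenyl acetate | COc1ccc(OC)c(OC(C)=O)c1OC | intermediate
6 | 3-[chloro(methoxy)methyl]-2,5,6-trimethoxyphenyl acetate (racemic, not isolated) | COc1cc(C(Cl)OC)c(OC)c(OC(C)=O)c1OC | intermediate
7 | 3-acetoxy-2,4,5-trimethoxybenzaldehyde | COc1cc(C=O)c(OC)c(OC(C)=O)c1OC | intermediate
8 | 2'-hydroxy-4',6'-bis(benzyloxy)acetophenone, i.e. 1-[2,4-bis(benzyloxy)-6-hydroxyphenyl]ethan-1-one | CC(=O)c1c(O)cc(OCc2ccccc2)cc1OCc1ccccc1 | starting material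
9 | 3-hydroxy-2,4,5-trimethoxybenzaldehyde (in the flask as its potassium phenoxide) | COc1cc(C=O)c(OC)c(O)c1OC | intermediate
10 | 1-[2,4-bis(benzyloxy)-6-hydroxyphenyl]-3-hydroxy-3-(3-hydroxy-2,4,5-trimethoxyphenyl)propan-1-one (racemic aldol adduct) | COc1cc(C(O)CC(=O)c2c(O)cc(OCc3ccccc3)cc2OCc2ccccc2)c(OC)c(O)c1OC | intermediate
11 | (E)-1-[2,4-bis(benzyloxy)-6-hydroxyphenyl]-3-(3-hydroxy-2,4,5-trimethoxyphenyl)prop-2-en-1-one | COc1cc(/C=C/C(=O)c2c(O)cc(OCc3ccccc3)cc2OCc2ccccc2)c(OC)c(O)c1OC | intermediate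
12 | 5,7-bis(benzyloxy)-2-(3-hydroxy-2,4,5-trimethoxyphenyl)-4H-chromen-4-one | COc1cc(-c2cc(=O)c3c(OCc4ccccc4)cc(OCc4ccccc4)cc3o2)c(OC)c(O)c1OC | intermediate
13 | 5,7-dihydroxy-2-(3-hydroxy-2,4,5-trimethoxyphenyl)-4H-chromen-4-one (achiral) | COc1cc(-c2cc(=O)c3c(O)cc(O)cc3o2)c(OC)c(O)c1OC | target

**Totals**
Total step count: 6. Longest linear sequence: 6 steps (1 to 13; 8 is bought).

**Steps most likely to fail**

Step 3 (the regiochemistry of the formylation is argued from electronics, not proven, and TiCl4 may touch the acetate). The fallback sets out from 1 and comes back at 9. It puts the carbon in first, at the known reactive position of 1, and the oxygen second. Vilsmeier–Haack formylation of 1 (POCl3, DMF, 0 to 80 °C, aq NaOAc) gives 2,4,5-trimethoxybenzaldehyde F1. Ethylene glycol with cat. TsOH in toluene (Dean–Stark) gives 2-(2,4,5-trimethoxyphenyl)-1,3-dioxolane F2. n-BuLi in THF at 0 °C removes the hydrogen between the two methoxy groups to give [3-(1,3-dioxolan-2-yl)-2,5,6-trimethoxyphenyl]lithium F3. B(OMe)3 gives dimethyl [3-(1,3-dioxolan-2-yl)-2,5,6-trimethoxyphenyl]boronate F4, and NaOH/H2O2 gives 3-(1,3-dioxolan-2-yl)-2,5,6-trimethoxyphenol F5. 1 M HCl in THF releases 9, which is isolated and used in step 4 in place of 7.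

Step 4 (a hindered, chelated ketone and an electron-rich aldehyde carrying a phenoxide may condense slowly). The fallback sets out from 7 (with 8) and comes back at 12, replacing the aldol disconnection by a Baker–Venkataraman sequence. Pinnick oxidation of 7 (NaClO2, NaH2PO4, 2-methylbut-2-ene, t-BuOH/H2O) gives 3-acetoxy-2,4,5-trimethoxybenzoic acid F6. (COCl)2 with cat. DMF in CH2Cl2 gives 3-acetoxy-2,4,5-trimethoxybenzoyl chloride F7. Acylation of the phenol of 8 (pyridine, cat. DMAP) gives 2-acetyl-3,5-bis(benzyloxy)phenyl 3-acetoxy-2,4,5-trimethoxybenzoate F8. KOH in pyridine at 50 °C brings about the acyl migration, with loss of the acetate, to give 1-[2,4-bis(benzyloxy)-6-hydroxyphenyl]-3-(3-hydroxy-2,4,5-trimethoxyphenyl)propane-1,3-dione F9. AcOH with cat. H2SO4 at 60 °C cyclodehydrates F9 to 12.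

Step 5 (the free, electron-rich ring B phenol may be iodinated or the oxidation may stall). The fallback sets out from 11 and comes back at 12, separating ring closure from oxidation and using no iodine. NaOAc in refluxing EtOH closes the chalcone by oxa-Michael addition to racemic 5,7-bis(benzyloxy)-2-(3-hydroxy-2,4,5-trimethoxyphenyl)chroman-4-one F10. Aerobic dehydrogenation with cat. Pd(OCOCF3)2 in DMSO under O2 (1 atm) at 100 °C then gives 12.

**Further compounds**
F1 | step 3 | 2,4,5-trimethoxybenzaldehyde | COc1cc(C=O)c(OC)cc1OC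
F2 | step 3 | 2-(2,4,5-trimethoxyphenyl)-1,3-dioxolane | COc1cc(C2OCCO2)c(OC)cc1OC
F3 | step 3 | [3-(1,3-dioxolan-2-yl)-2,5,6-trimethoxyphenyl]lithium | COc1cc(C2OCCO2)c(OC)c([Li])c1OC
F4 | step 3 | dimethyl [3-(1,3-dioxolan-2-yl)-2,5,6-trimethoxyphenyl]boronate | COc1cc(C2OCCO2)c(OC)c(B(OC)OC)c1OC
F5 | step 3 | 3-(1,3-dioxolan-2-yl)-2,5,6-trimethoxyphenol | COc1cc(C2OCCO2)c(OC)c(O)c1OC
F6 | step 4 | 3-acetoxy-2,4,5-trimethoxybenzoic acid | COc1cc(C(=O)O)c(OC)c(OC(C)=O)c1OC
F7 | step 4 | 3-acetoxy-2,4,5-trimethoxybenzoyl chloride | COc1cc(C(=O)Cl)c(OC)c(OC(C)=O)c1OC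
F8 | step 4 | 2-acetyl-3,5-bis(benzyloxy)phenyl 3-acetoxy-2,4,5-trimethoxybenzoate | COc1cc(C(=O)Oc2cc(OCc3ccccc3)cc(OCc3ccccc3)c2C(C)=O)c(OC)c(OC(C)=O)c1OC
F9 | step 4 | 1-[2,4-bis(benzyloxy)-6-hydroxyphenyl]-3-(3-hydroxy-2,4,5-trimethoxyphenyl)propane-1,3-dione | COc1cc(C(=O)CC(=O)c2c(O)cc(OCc3ccccc3)cc2OCc2ccccc2)c(OC)c(O)c1OC
F10 | step 5 | 5,7-bis(benzyloxy)-2-(3-hydroxy-2,4,5-trimethoxyphenyl)chroman-4-one (racemic) | COc1cc(C2CC(=O)c3c(OCc4ccccc4)cc(OCc4ccccc4)cc3O2)c(OC)c(O)c1OC
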